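**Plan**
1. Retrosynthesis: the C14'–C15' sp2–sp2 bond is cut first (Stille union of C24 iodide 36 and C26 stannane 19). Then C7'=C8' and C7=C8 (HWE) release one common C9 iodotrienyl phosphonate 8 from both halves, and C14–C15 (Stille) releases the C15=C15' vinylene as distannane 18. Last, C5'=C6', the oxirane C–O bonds, C3'=C4' and C3=C4 lead back to two antipodal lavandulyl end groups.
2. Forward: phosphonate 8 (steps 1–5); right half grown from C2 to C15' (steps 6–13); left half grown from C2' to C14' (steps 14–24), its only ring, the C3'–C4' oxirane, arising in step 20 from an E-enone; union in step 25, desilylation in step 26.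
3. Stereochemistry: C2 (S) from natural (R)-lavandulol (chiral pool; its isopropenyl, CH2OH and prenyl carbons become C1, C3 and the C2 side chain). C2' (R) from an Evans dienolate alkylation on the (S)-benzyloxazolidinone. C3'/C4' from (R)-BINOL–lanthanum-controlled epoxidation. The twelve E chain alkenes from carboalumination, stabilised Wittig/HWE steps and stereoretentive palladium couplings.
4. Enabling feature: C14' is the unsubstituted CH end of the C13'-methyl alkene and C15' a CH of the unbranched trans C15=C15' vinylene, so the bond joins two unhindered E-alkenyl CH carbons of one uninterrupted dodecaene. The same I–CH=C(CH3)–CH=CH–CH=C(CH3)–CH2 unit sits on both sides (C14→C8 and C14'→C8'), and the C3'–C4' oxirane and the prenyl C=C are remote spectators.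
5. Remark: carotenoid locants are used (primed = oxirane half); (R)-(−)-lavandulol is assumed to be purchasable as the natural terpene alcohol; all polyenes are handled under argon in the dark.

Key step: step 25

**Common C9 phosphonate**

Step 1
Reactants: 1 (2E)-pent-2-en-4-yn-1-ol
Product: 2 (2E,4E)-5-iodo-4-methylpenta-2,4-dien-1-ol
Conditions: Me3Al (3 equiv), Cp2ZrCl2 (25 mol %), CH2Cl2, 0 °C to rt; then I2, THF, −30 to 0 °C
Reagents that add atoms: trimethylaluminium C[Al](C)C; iodine II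
Why: Negishi carboalumination adds Me–Al syn across the terminal alkyne with methyl on the internal carbon (future C13/C13'), and iodinolysis with retention should give the E-configured I–CH=C(CH3) terminus.

Step 2
Reactants: 2 (2E,4E)-5-iodo-4-methylpenta-2,4-dien-1-ol; 3 ethyl 2-(triphenyl-λ5-phosphanylidene)propanoate
Product: 5 ethyl (2E,4E,6E)-7-iodo-2,6-dimethylhepta-2,4,6-trienoate, via iododienal 4 (not isolated)
Conditions: MnO2 (15 equiv), 3 (1.3 equiv), CH2Cl2, rt, dark
Reagents that add atoms: none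
Why: Tandem MnO2 oxidation–Wittig olefination traps the labile dienal at once with the stabilised α-methyl ylide, which should give the E trisubstituted alkene.

Step 3
Reactants: 5 ethyl (2E,4E,6E)-7-iodo-2,6-dimethylhepta-2,4,6-trienoate
Product: 6 (2E,4E,6E)-7-iodo-2,6-dimethylhepta-2,4,6-trien-1-ol
Conditions: i-Bu2AlH (2.2 equiv), CH2Cl2, −78 °C
Reagents that add atoms: none
Why: Hydride reduction of the conjugated ester to the allylic alcohol at low temperature should leave the alkenyl iodide and the triene geometry untouched.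

Step 4
Reactants: 6 (2E,4E,6E)-7-iodo-2,6-dimethylhepta-2,4,6-trien-1-ol
Product: 7 (1E,3E,5E)-7-bromo-1-iodo-2,6-dimethylhepta-1,3,5-triene
Conditions: PBr3 (0.4 equiv), Et2O, 0 °C, dark; used crude
Reagents that add atoms: phosphorus tribromide BrP(Br)Br
Why: SN2 bromination of the primary allylic alcohol at 0 °C should proceed without allylic transposition.

Step 5
Reactants: 7 (1E,3E,5E)-7-bromo-1-iodo-2,6-dimethylhepta-1,3,5-triene
Product: 8 diethyl [(2E,4E,6E)-7-iodo-2,6-dimethylhepta-2,4,6-trien-1-yl]phosphonate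
Conditions: P(OEt)3 (3 equiv, neat), 80 °C
Reagents that add atoms: triethyl phosphite CCOP(OCC)OCC
Why: Michaelis–Arbuzov reaction of the primary allylic bromide should give the phosphonate, the alkenyl iodide being inert to the phosphite without a metal catalyst.

**Right half (C26 stannane)**

Step 6
Reactants: 9 (R)-(−)-lavandulol
Product: 10 (3S)-3-(hydroxymethyl)-2,6-dimethylheptane-2,6-diol
Conditions: Mn(dpm)3 (10 mol %), PhSiH3 (4 equiv), O2 (1 atm), i-PrOH/CH2Cl2, 0 °C to rt
Reagents that add atoms: dioxygen O=O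
Why: Mukaiyama hydration (hydrogen-atom transfer to the less substituted alkene carbon, then O2 trapping of each tertiary radical) should hydrate both alkenes with Markovnikov regiochemistry, while the chiral-pool centre (future C2), never a radical centre, is retained.

Step 7
Reactants: 10 (3S)-3-(hydroxymethyl)-2,6-dimethylheptane-2,6-diol
Product: 11 (3S)-2,6-dimethyl-2,6-bis[(triethylsilyl)oxy]-3-{[(triethylsilyl)oxy]methyl}heptane
Conditions: Et3SiOTf (3.6 equiv), 2,6-lutidine (5 equiv), CH2Cl2, −78 to 0 °C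
Reagents that add atoms: triethylsilyl trifluoromethanesulfonate CC[Si](CC)(CC)OS(=O)(=O)C(F)(F)F
Why: Silyl triflate silylation reaches the tertiary hydroxyls, whose TES ethers block retro-aldol cleavage and lactol formation in the aldehyde that follows.

Step 8
Reactants: 11 (3S)-2,6-dimethyl-2,6-bis[(triethylsilyl)oxy]-3-{[(triethylsilyl)oxy]methyl}heptane
Product: 12 (2R)-5-methyl-5-[(triethylsilyl)oxy]-2-{2-[(triethylsilyl)oxy]propan-2-yl}hexanal
Conditions: (COCl)2, DMSO, CH2Cl2, −78 to −30 °C; then Et3N, −78 to 0 °C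
Reagents that add atoms: none
Why: Under Swern conditions the unhindered primary TES ether is cleaved and oxidised directly to the aldehyde while the tertiary TES ethers persist, and the low temperature should preserve the α-stereocentre.

Step 9
Reactants: 12 (2R)-5-methyl-5-[(triethylsilyl)oxy]-2-{2-[(triethylsilyl)oxy]propan-2-yl}hexanal; 13 triethyl 3-methyl-4-phosphonocrotonate
Product: 14 ethyl (2E,4E,6S)-3,9-dimethyl-9-[(triethylsilyl)oxy]-6-{2-[(triethylsilyl)oxy]propan-2-yl}deca-2,4-dienoate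
Conditions: LiN(SiMe3)2, THF/DMPU, −78 to 0 °C
Reagents that add atoms: none
Why: The vinylogous Horner–Wadsworth–Emmons reaction should form the E C3=C4 alkene with the C5=C6 alkene mainly E (a minor 2Z isomer is removed by chromatography) without epimerising C2.

Step 10
Reactants: 14 ethyl (2E,4E,6S)-3,9-dimethyl-9-[(triethylsilyl)oxy]-6-{2-[(triethylsilyl)oxy]propan-2-yl}deca-2,4-dienoate
Product: 15 (2E,4E,6S)-3,9-dimethyl-9-[(triethylsilyl)oxy]-6-{2-[(triethylsilyl)oxy]propan-2-yl}deca-2,4-dien-1-ol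
Conditions: i-Bu2AlH (2.2 equiv), CH2Cl2, −78 °C
Reagents that add atoms: none
Why: 1,2-Reduction of the dienoate by the aluminium hydride should stop cleanly at the allylic alcohol and leave the silyl ethers intact.

Step 11
Reactants: 15 (2E,4E,6S)-3,9-dimethyl-9-[(triethylsilyl)oxy]-6-{2-[(triethylsilyl)oxy]propan-2-yl}deca-2,4-dien-1-ol
Product: 16 (2E,4E,6S)-3,9-dimethyl-9-[(triethylsilyl)oxy]-6-{2-[(triethylsilyl)oxy]propan-2-yl}deca-2,4-dienal
Conditions: MnO2 (15 equiv), CH2Cl2, rt
Reagents that add atoms: none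
Why: MnO2 oxidises allylic alcohols selectively to enals under neutral conditions without E/Z isomerisation.

Step 12
Reactants: 16 (2E,4E,6S)-3,9-dimethyl-9-[(triethylsilyl)oxy]-6-{2-[(triethylsilyl)oxy]propan-2-yl}deca-2,4-dienal; 8 diethyl [(2E,4E,6E)-7-iodo-2,6-dimethylhepta-2,4,6-trien-1-yl]phosphonate
Product: 17 (1E,3E,5E,7E,9E,11E,13S)-1-iodo-2,6,10,16-tetramethyl-16-[(triethylsilyl)oxy]-13-{2-[(triethylsilyl)oxy]propan-2-yl}heptadeca-1,3,5,7,9,11-hexaene
Conditions: NaN(SiMe3)2, THF, −78 to 0 °C, dark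
Reagents that add atoms: none
Why: Horner–Wadsworth–Emmons olefination with a polyenyl phosphonate, the classical way to extend retinoid chains, should form C7=C8 E-selectively, and the amide base does not attack the alkenyl iodide.

Step 13
Reactants: 17 (1E,3E,5E,7E,9E,11E,13S)-1-iodo-2,6,10,16-tetramethyl-16-[(triethylsilyl)oxy]-13-{2-[(triethylsilyl)oxy]propan-2-yl}heptadeca-1,3,5,7,9,11-hexaene; 18 (E)-1,2-bis(tributylstannyl)ethene
Product: 19 tributyl[(1E,3E,5E,7E,9E,11E,13E,15S)-4,8,12,18-tetramethyl-18-[(triethylsilyl)oxy]-15-{2-[(triethylsilyl)oxy]propan-2-yl}nonadeca-1,3,5,7,9,11,13-heptaen-1-yl]stannane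
Conditions: 18 (4 equiv), PdCl2(MeCN)2 (5 mol %), DMF/THF, rt, dark; Et3N-deactivated silica
Reagents that add atoms: none
Why: Stille coupling with excess distannane should replace iodine at C14 by the trans-2-stannylvinyl group with retention at both alkenes, the excess suppressing double coupling.

**Left half (C24 iodide)**

Step 14
Reactants: 20 (4S)-4-benzyl-1,3-oxazolidin-2-one; 21 3-methylbut-2-enoyl chloride
Product: 22 (4S)-4-benzyl-3-(3-methylbut-2-enoyl)-1,3-oxazolidin-2-one
Conditions: n-BuLi, THF, −78 °C; then 21, −78 to 0 °C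
Reagents that add atoms: none
Why: N-Acylation of the lithiated oxazolidinone with the acid chloride installs the Evans auxiliary.

Step 15
Reactants: 22 (4S)-4-benzyl-3-(3-methylbut-2-enoyl)-1,3-oxazolidin-2-one; 23 1-bromo-3-methylbut-2-ene
Product: 24 (4S)-4-benzyl-3-[(2S)-5-methyl-2-(prop-1-en-2-yl)hex-4-enoyl]-1,3-oxazolidin-2-one
Conditions: NaN(SiMe3)2, THF, −78 °C; then 23, −78 to −40 °C
Reagents that add atoms: none
Why: In this Evans alkylation the chelated Z(O)-sodium dienolate reacts at its α-carbon (deconjugative alkylation) on the face opposite the benzyl group, which should set the 2S centre (future C2').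

Step 16
Reactants: 24 (4S)-4-benzyl-3-[(2S)-5-methyl-2-(prop-1-en-2-yl)hex-4-enoyl]-1,3-oxazolidin-2-one
Product: 25 (S)-lavandulol
Conditions: LiBH4, H2O (1 equiv), Et2O, 0 °C
Reagents that add atoms: none
Why: Reductive cleavage of the imide gives the primary alcohol without touching the β,γ-unsaturated stereocentre and returns the auxiliary.

Step 17
Reactants: 25 (S)-lavandulol
Product: 26 (2R)-2-(2-hydroxypropan-2-yl)-5-methylhex-4-en-1-ol
Conditions: Co(acac)2 (20 mol %), PhSiH3 (1.2 equiv), O2 (1 atm), THF, 0 °C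
Reagents that add atoms: dioxygen O=O
Why: In this Mukaiyama hydration hydrogen-atom transfer is faster to the unhindered CH2 terminus of the 1,1-disubstituted alkene than to the trisubstituted prenyl alkene, so with limiting silane only the isopropenyl group should become the tertiary alcohol.

Step 18
Reactants: 26 (2R)-2-(2-hydroxypropan-2-yl)-5-methylhex-4-en-1-ol
Product: 27 triethyl{[(2R)-5-methyl-2-{2-[(triethylsilyl)oxy]propan-2-yl}hex-4-en-1-yl]oxy}silane
Conditions: Et3SiOTf (2.4 equiv), 2,6-lutidine (4 equiv), CH2Cl2, −78 to 0 °C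
Reagents that add atoms: triethylsilyl trifluoromethanesulfonate CC[Si](CC)(CC)OS(=O)(=O)C(F)(F)F
Why: Silyl triflate silylation protects the tertiary hydroxyl for the rest of the route and makes the primary position ready for direct oxidation.

Step 19
Reactants: 27 triethyl{[(2R)-5-methyl-2-{2-[(triethylsilyl)oxy]propan-2-yl}hex-4-en-1-yl]oxy}silane; 28 1-(triphenyl-λ5-phosphanylidene)propan-2-one
Product: 30 (3E,5R)-8-methyl-5-{2-[(triethylsilyl)oxy]propan-2-yl}nona-3,7-dien-2-one, via aldehyde 29 (not isolated)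
Conditions: (COCl)2, DMSO, CH2Cl2, −78 to −30 °C; Et3N; then 28 (2 equiv), −78 °C to rt (40 °C if slow)
Reagents that add atoms: none
Why: In this one-pot Swern oxidation–Wittig olefination the primary TES ether is oxidised to the α-branched aldehyde, which is trapped without isolation by the stabilised ylide to give the E-enone.

Step 20
Reactants: 30 (3E,5R)-8-methyl-5-{2-[(triethylsilyl)oxy]propan-2-yl}nona-3,7-dien-2-one
Product: 31 1-[(2S,3R)-3-{(3R)-2,6-dimethyl-2-[(triethylsilyl)oxy]hept-5-en-3-yl}oxiran-2-yl]ethan-1-one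
Conditions: La(O-i-Pr)3, (R)-BINOL, Ph3As=O (10 mol % each), t-BuOOH (1.5 equiv, decane), 4 Å MS, THF, rt
Reagents that add atoms: tert-butyl hydroperoxide CC(C)(C)OO
Why: In this lanthanum–BINOL-catalysed Weitz–Scheffer epoxidation the metal-bound peroxide adds to C3' of the E-enone and the enolate closes 3-exo-tet onto the O–O bond to give the trans oxirane, the (R)-BINOL complex (αS,βR sense for E-enones, as recalled from the literature and to be confirmed on a model enone) being expected to override the C2' centre and set both oxirane carbons, while the electron-rich prenyl alkene is inert to the nucleophilic oxidant.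

Step 21
Reactants: 31 1-[(2S,3R)-3-{(3R)-2,6-dimethyl-2-[(triethylsilyl)oxy]hept-5-en-3-yl}oxiran-2-yl]ethan-1-one; 32 triethyl phosphonoacetate
Product: 33 ethyl (2E)-3-[(2R,3R)-3-{(3R)-2,6-dimethyl-2-[(triethylsilyl)oxy]hept-5-en-3-yl}oxiran-2-yl]but-2-enoate
Conditions: NaH, THF, 0 °C to rt
Reagents that add atoms: none
Why: Horner–Wadsworth–Emmons olefination of the epoxy methyl ketone should place the ester trans to the larger oxiranyl group (E C5'=C6'; any Z isomer is separated), the oxirane CH not being enolisable.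

Step 22
Reactants: 33 ethyl (2E)-3-[(2R,3R)-3-{(3R)-2,6-dimethyl-2-[(triethylsilyl)oxy]hept-5-en-3-yl}oxiran-2-yl]but-2-enoate
Product: 34 (2E)-3-[(2R,3R)-3-{(3R)-2,6-dimethyl-2-[(triethylsilyl)oxy]hept-5-en-3-yl}oxiran-2-yl]but-2-en-1-ol
Conditions: i-Bu2AlH (2.2 equiv), CH2Cl2, −78 °C
Reagents that add atoms: none
Why: At −78 °C hydride reduction of the ester is much faster than attack on the vinyl oxirane, so the epoxy allylic alcohol should result.

Step 23
Reactants: 34 (2E)-3-[(2R,3R)-3-{(3R)-2,6-dimethyl-2-[(triethylsilyl)oxy]hept-5-en-3-yl}oxiran-2-yl]but-2-en-1-ol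
Product: 35 (2E)-3-[(2R,3R)-3-{(3R)-2,6-dimethyl-2-[(triethylsilyl)oxy]hept-5-en-3-yl}oxiran-2-yl]but-2-enal
Conditions: MnO2 (15 equiv), CH2Cl2, rt
Reagents that add atoms: none
Why: Neutral MnO2 oxidation of the allylic alcohol should spare the oxirane and the prenyl alkene.

Step 24
Reactants: 35 (2E)-3-[(2R,3R)-3-{(3R)-2,6-dimethyl-2-[(triethylsilyl)oxy]hept-5-en-3-yl}oxiran-2-yl]but-2-enal; 8 diethyl [(2E,4E,6E)-7-iodo-2,6-dimethylhepta-2,4,6-trien-1-yl]phosphonate
Product: 36 (2R,3R)-2-{(3R)-2,6-dimethyl-2-[(triethylsilyl)oxy]hept-5-en-3-yl}-3-[(2E,4E,6E,8E,10E)-11-iodo-6,10-dimethylundeca-2,4,6,8,10-pentaen-2-yl]oxirane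
Conditions: NaN(SiMe3)2, THF, −78 to 0 °C, dark
Reagents that add atoms: none
Why: The same polyenyl-phosphonate Horner–Wadsworth–Emmons olefination as in step 12 should form C7'=C8' E-selectively, the enal reacting faster than the oxirane under cold basic conditions.

**Union and deprotection**

Step 25
Reactants: 36 (2R,3R)-2-{(3R)-2,6-dimethyl-2-[(triethylsilyl)oxy]hept-5-en-3-yl}-3-[(2E,4E,6E,8E,10E)-11-iodo-6,10-dimethylundeca-2,4,6,8,10-pentaen-2-yl]oxirane; 19 tributyl[(1E,3E,5E,7E,9E,11E,13E,15S)-4,8,12,18-tetramethyl-18-[(triethylsilyl)oxy]-15-{2-[(triethylsilyl)oxy]propan-2-yl}nonadeca-1,3,5,7,9,11,13-heptaen-1-yl]stannane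
Product: 37 tris(triethylsilyl) ether of the target (silylated at the C1, C1' and side-chain tertiary hydroxyls)
Conditions: 19 (1.2 equiv), Pd2(dba)3·CHCl3 (5 mol %), AsPh3 (40 mol %), degassed NMP, rt, dark
Reagents that add atoms: none
Why: Zerovalent palladium inserts into the C14'–I bond of 36, the tributylstannyl group of 19 transfers its C15' carbon to palladium, and reductive elimination forms the C14'–C15' sp2–sp2 bond that completes the conjugated dodecaene. The closest known reaction type is the Stille coupling of polyenyl stannanes with alkenyl iodides used for carotenoid and retinoid chains. No ring is closed and no stereocentre is created; the E geometries at C13'=C14' and C15'=C15 are carried through because oxidative addition, transmetalation and reductive elimination are stereoretentive at sp2 carbon. The step needs chemoselectivity for C–I insertion over ionisation of the C3'–C4' vinyl oxirane to a π-allyl complex, which should be secured by the much faster insertion into the unhindered alkenyl iodide, the weakly donating arsine ligand, room temperature and neutral conditions free of base and Lewis acid. Site selectivity is inherent because 36 has one C–I bond and 19 one C–Sn bond, and the C2/C2' centres, TES ethers and prenyl alkene are remote spectators.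

Step 26
Reactants: 37 tris(triethylsilyl) ether of the target
Product: 38 (2S,2'R,3'R,4'R)-3',4'-epoxy-2-(3-hydroxy-3-methylbutyl)-2'-(3-methylbut-2-en-1-yl)-3,4-didehydro-1,2,1',2'-tetrahydro-ψ,ψ-carotene-1,1'-diol (target)
Conditions: Bu4NF (6 equiv), THF, 0 °C to rt, dark; deactivated silica
Reagents that add atoms: none
Why: Fluoride-mediated desilylation cleaves the three tertiary Si–O bonds under non-acidic conditions, which should spare the acid-labile polyenyl oxirane and all stereocentres.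

**Compound list**
1 | (2E)-pent-2-en-4-yn-1-ol | C#C/C=C/CO | starting material
2 | (2E,4E)-5-iodo-4-methylpenta-2,4-dien-1-ol | OC/C=C/C(C)=C/I | intermediate
3 | ethyl 2-(triphenyl-λ5-phosphanylidene)propanoate | CCOC(=O)C(C)=P(c1ccccc1)(c1ccccc1)c1ccccc1 | starting material
4 | (2E,4E)-5-iodo-4-methylpenta-2,4-dienal (not isolated) | O=C/C=C/C(C)=C/I | intermediate
5 | ethyl (2E,4E,6E)-7-iodo-2,6-dimethylhepta-2,4,6-trienoate | CCOC(=O)/C(C)=C/C=C/C(C)=C/I | intermediate
6 | (2E,4E,6E)-7-iodo-2,6-dimethylhepta-2,4,6-trien-1-ol | OC/C(C)=C/C=C/C(C)=C/I | intermediate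
7 | (1E,3E,5E)-7-bromo-1-iodo-2,6-dimethylhepta-1,3,5-triene | BrC/C(C)=C/C=C/C(C)=C/I | intermediate
8 | diethyl [(2E,4E,6E)-7-iodo-2,6-dimethylhepta-2,4,6-trien-1-yl]phosphonate | CCOP(=O)(OCC)C/C(C)=C/C=C/C(C)=C/I | intermediate
9 | (R)-(−)-lavandulol, (2R)-5-methyl-2-(prop-1-en-2-yl)hex-4-en-1-ol | CC(C)=CC[C@@H](CO)C(C)=C | starting material
10 | (3S)-3-(hydroxymethyl)-2,6-dimethylheptane-2,6-diol | CC(C)(O)CC[C@@H](CO)C(C)(C)O | intermediate
11 | (3S)-2,6-dimethyl-2,6-bis[(triethylsilyl)oxy]-3-{[(triethylsilyl)oxy]methyl}heptane | CC(C)(O[Si](CC)(CC)CC)CC[C@@H](CO[Si](CC)(CC)CC)C(C)(C)O[Si](CC)(CC)CC | intermediate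
12 | (2R)-5-methyl-5-[(triethylsilyl)oxy]-2-{2-[(triethylsilyl)oxy]propan-2-yl}hexanal | CC(C)(O[Si](CC)(CC)CC)CC[C@@H](C=O)C(C)(C)O[Si](CC)(CC)CC | intermediate
13 | triethyl 3-methyl-4-phosphonocrotonate (commercial E/Z mixture, drawn 2E) | CCOC(=O)/C=C(\C)CP(=O)(OCC)OCC | starting material
14 | ethyl (2E,4E,6S)-3,9-dimethyl-9-[(triethylsilyl)oxy]-6-{2-[(triethylsilyl)oxy]propan-2-yl}deca-2,4-dienoate | CCOC(=O)/C=C(C)/C=C/[C@H](CCC(C)(C)O[Si](CC)(CC)CC)C(C)(C)O[Si](CC)(CC)CC | intermediate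
15 | (2E,4E,6S)-3,9-dimethyl-9-[(triethylsilyl)oxy]-6-{2-[(triethylsilyl)oxy]propan-2-yl}deca-2,4-dien-1-ol | OC/C=C(C)/C=C/[C@H](CCC(C)(C)O[Si](CC)(CC)CC)C(C)(C)O[Si](CC)(CC)CC | intermediate
16 | (2E,4E,6S)-3,9-dimethyl-9-[(triethylsilyl)oxy]-6-{2-[(triethylsilyl)oxy]propan-2-yl}deca-2,4-dienal | O=C/C=C(C)/C=C/[C@H](CCC(C)(C)O[Si](CC)(CC)CC)C(C)(C)O[Si](CC)(CC)CC | intermediate
17 | (1E,3E,5E,7E,9E,11E,13S)-1-iodo-2,6,10,16-tetramethyl-16-[(triethylsilyl)oxy]-13-{2-[(triethylsilyl)oxy]propan-2-yl}heptadeca-1,3,5,7,9,11-hexaene | I/C=C(C)/C=C/C=C(C)/C=C/C=C(C)/C=C/[C@H](CCC(C)(C)O[Si](CC)(CC)CC)C(C)(C)O[Si](CC)(CC)CC | intermediate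
18 | (E)-1,2-bis(tributylstannyl)ethene | CCCC[Sn](CCCC)(CCCC)/C=C/[Sn](CCCC)(CCCC)CCCC | starting material
19 | tributyl[(1E,3E,5E,7E,9E,11E,13E,15S)-4,8,12,18-tetramethyl-18-[(triethylsilyl)oxy]-15-{2-[(triethylsilyl)oxy]propan-2-yl}nonadeca-1,3,5,7,9,11,13-heptaen-1-yl]stannane | CCCC[Sn](CCCC)(CCCC)/C=C/C=C(C)/C=C/C=C(C)/C=C/C=C(C)/C=C/[C@H](CCC(C)(C)O[Si](CC)(CC)CC)C(C)(C)O[Si](CC)(CC)CC | intermediate
20 | (4S)-4-benzyl-1,3-oxazolidin-2-one | O=C1OC[C@H](Cc2ccccc2)N1 | starting material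
21 | 3-methylbut-2-enoyl chloride | CC(C)=CC(Cl)=O | starting material
22 | (4S)-4-benzyl-3-(3-methylbut-2-enoyl)-1,3-oxazolidin-2-one | CC(C)=CC(=O)N1[C@@H](Cc2ccccc2)COC1=O | intermediate
23 | 1-bromo-3-methylbut-2-ene | CC(C)=CCBr | starting material
24 | (4S)-4-benzyl-3-[(2S)-5-methyl-2-(prop-1-en-2-yl)hex-4-enoyl]-1,3-oxazolidin-2-one | CC(C)=CC[C@H](C(=O)N1[C@@H](Cc2ccccc2)COC1=O)C(C)=C | intermediate
25 | (S)-lavandulol, (2S)-5-methyl-2-(prop-1-en-2-yl)hex-4-en-1-ol | CC(C)=CC[C@H](CO)C(C)=C | intermediate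
26 | (2R)-2-(2-hydroxypropan-2-yl)-5-methylhex-4-en-1-ol | CC(C)=CC[C@H](CO)C(C)(C)O | intermediate
27 | triethyl{[(2R)-5-methyl-2-{2-[(triethylsilyl)oxy]propan-2-yl}hex-4-en-1-yl]oxy}silane | CC(C)=CC[C@H](CO[Si](CC)(CC)CC)C(C)(C)O[Si](CC)(CC)CC | intermediate
28 | 1-(triphenyl-λ5-phosphanylidene)propan-2-one | CC(=O)C=P(c1ccccc1)(c1ccccc1)c1ccccc1 | starting material
29 | (2S)-5-methyl-2-{2-[(triethylsilyl)oxy]propan-2-yl}hex-4-enal (not isolated) | CC(C)=CC[C@H](C=O)C(C)(C)O[Si](CC)(CC)CC | intermediate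
30 | (3E,5R)-8-methyl-5-{2-[(triethylsilyl)oxy]propan-2-yl}nona-3,7-dien-2-one | CC(C)=CC[C@H](/C=C/C(C)=O)C(C)(C)O[Si](CC)(CC)CC | intermediate
31 | 1-[(2S,3R)-3-{(3R)-2,6-dimethyl-2-[(triethylsilyl)oxy]hept-5-en-3-yl}oxiran-2-yl]ethan-1-one | CC(C)=CC[C@H]([C@H]1O[C@@H]1C(C)=O)C(C)(C)O[Si](CC)(CC)CC | intermediate
32 | triethyl phosphonoacetate | CCOC(=O)CP(=O)(OCC)OCC | starting material
33 | ethyl (2E)-3-[(2R,3R)-3-{(3R)-2,6-dimethyl-2-[(triethylsilyl)oxy]hept-5-en-3-yl}oxiran-2-yl]but-2-enoate | CC(C)=CC[C@H]([C@H]1O[C@@H]1/C(C)=C/C(=O)OCC)C(C)(C)O[Si](CC)(CC)CC | intermediate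
34 | (2E)-3-[(2R,3R)-3-{(3R)-2,6-dimethyl-2-[(triethylsilyl)oxy]hept-5-en-3-yl}oxiran-2-yl]but-2-en-1-ol | CC(C)=CC[C@H]([C@H]1O[C@@H]1/C(C)=C/CO)C(C)(C)O[Si](CC)(CC)CC | intermediate
35 | (2E)-3-[(2R,3R)-3-{(3R)-2,6-dimethyl-2-[(triethylsilyl)oxy]hept-5-en-3-yl}oxiran-2-yl]but-2-enal | CC(C)=CC[C@H]([C@H]1O[C@@H]1/C(C)=C/C=O)C(C)(C)O[Si](CC)(CC)CC | intermediate
36 | (2R,3R)-2-{(3R)-2,6-dimethyl-2-[(triethylsilyl)oxy]hept-5-en-3-yl}-3-[(2E,4E,6E,8E,10E)-11-iodo-6,10-dimethylundeca-2,4,6,8,10-pentaen-2-yl]oxirane | CC(C)=CC[C@H]([C@H]1O[C@@H]1/C(C)=C/C=C/C(C)=C/C=C/C(C)=C/I)C(C)(C)O[Si](CC)(CC)CC | intermediate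
37 | tris(triethylsilyl) ether of 38 at the C1, C1' and side-chain tertiary hydroxyls | CC(C)=CC[C@H]([C@H]1O[C@@H]1/C(C)=C/C=C/C(C)=C/C=C/C(C)=C/C=C/C=C(C)/C=C/C=C(C)/C=C/C=C(C)/C=C/[C@H](CCC(C)(C)O[Si](CC)(CC)CC)C(C)(C)O[Si](CC)(CC)CC)C(C)(C)O[Si](CC)(CC)CC | intermediate
38 | (2S,2'R,3'R,4'R)-3',4'-epoxy-2-(3-hydroxy-3-methylbutyl)-2'-(3-methylbut-2-en-1-yl)-3,4-didehydro-1,2,1',2'-tetrahydro-ψ,ψ-carotene-1,1'-diol | CC(C)=CC[C@H]([C@H]1O[C@@H]1/C(C)=C/C=C/C(C)=C/C=C/C(C)=C/C=C/C=C(C)/C=C/C=C(C)/C=C/C=C(C)/C=C/[C@H](CCC(C)(C)O)C(C)(C)O)C(C)(C)O | target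

**Step count**
Total: 26 steps. Longest linear sequence: 13 steps (steps 14–26).

**Steps most likely to fail**

Step 25 (key Stille union). What may go wrong: ionisation of the vinyl oxirane by zerovalent palladium, or protodestannylation and E/Z isomerisation of the long stannane, outrunning the cross-coupling. Fallback: the palladium step is moved ahead of the oxirane. Setting out from stannane 19 and phosphonate 8, the same Stille conditions should join C15' to C14' and give the all-E C35 decaenyl phosphonate F1, which never meets an epoxide under palladium. Its sodium anion (NaN(SiMe3)2, THF, −78 to 0 °C) is then condensed with epoxy enal 35 in a Horner–Wadsworth–Emmons reaction that forms C7'=C8' last and returns to the route at 37.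

Step 20 (enone epoxidation). What may go wrong: poor facial selectivity from a catalyst–substrate mismatch, or the opposite sense of induction to that assumed for the (R)-BINOL complex, or sluggish conjugate addition at the hindered β-carbon. Fallback: a hydroxyl-directed electrophilic epoxidation replaces the nucleophilic one. Setting out from enone 30, Corey–Bakshi–Shibata reduction with the (S)-methyl oxazaborolidine and catecholborane (toluene, −78 °C) should give the (2R,3E,5R)-allylic alcohol F2. Sharpless epoxidation with Ti(O-i-Pr)4, D-(−)-diisopropyl tartrate and t-BuOOH (4 Å MS, CH2Cl2, −20 °C), the matched pairing for this carbinol and inert to the prenyl alkene, should give the erythro epoxy alcohol F3. Dess–Martin oxidation (NaHCO3, CH2Cl2) returns to the route at epoxy ketone 31.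

Step 13 (mono-Stille to the heptaenyl stannane). What may go wrong: double coupling of the distannane and loss of tin from the polyenyl stannane during purification. Fallback: boron replaces tin. Setting out from iodide 17, Suzuki–Miyaura coupling at the pinacol boronate end of commercial (E)-2-(4,4,5,5-tetramethyl-1,3,2-dioxaborolan-2-yl)ethenylboronic acid MIDA ester (PdCl2(dppf), K3PO4, DMSO, rt) should give the bench-stable heptaenyl MIDA boronate F4. Slow-release Suzuki–Miyaura coupling of F4 with iodide 36 (Pd(OAc)2, XPhos, aq. NaOH, THF, rt) forms the C14'–C15' bond and returns to the route at 37.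

**Further compounds**
F1 | step 25 | diethyl [(2E,4E,6E,8E,10E,12E,14E,16E,18E,20E,22S)-2,6,11,15,19,25-hexamethyl-25-[(triethylsilyl)oxy]-22-{2-[(triethylsilyl)oxy]propan-2-yl}hexacosa-2,4,6,8,10,12,14,16,18,20-decaen-1-yl]phosphonate | CCOP(=O)(OCC)C/C(C)=C/C=C/C(C)=C/C=C/C=C(C)/C=C/C=C(C)/C=C/C=C(C)/C=C/[C@H](CCC(C)(C)O[Si](CC)(CC)CC)C(C)(C)O[Si](CC)(CC)CC
F2 | step 20 | (2R,3E,5R)-8-methyl-5-{2-[(triethylsilyl)oxy]propan-2-yl}nona-3,7-dien-2-ol | CC(C)=CC[C@H](/C=C/[C@@H](C)O)C(C)(C)O[Si](CC)(CC)CC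
F3 | step 20 | (1R)-1-[(2R,3R)-3-{(3R)-2,6-dimethyl-2-[(triethylsilyl)oxy]hept-5-en-3-yl}oxiran-2-yl]ethan-1-ol | CC(C)=CC[C@H]([C@H]1O[C@@H]1[C@@H](C)O)C(C)(C)O[Si](CC)(CC)CC
F4 | step 13 | 6-methyl-2-[(1E,3E,5E,7E,9E,11E,13E,15S)-4,8,12,18-tetramethyl-18-[(triethylsilyl)oxy]-15-{2-[(triethylsilyl)oxy]propan-2-yl}nonadeca-1,3,5,7,9,11,13-heptaen-1-yl]-1,3,6,2-dioxazaborocane-4,8-dione | CN1CC(=O)OB(/C=C/C=C(C)/C=C/C=C(C)/C=C/C=C(C)/C=C/[C@H](CCC(C)(C)O[Si](CC)(CC)CC)C(C)(C)O[Si](CC)(CC)CC)OC(=O)C1
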